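## Retrosynthetic overview

- **Feature the strategy rests on:** in guaiane numbering, the 2-methylcyclopent-2-enone C1–C2–C3(=O)–C4(C15)=C5 is fused through C1–C5 to the seven-membered ring C1/C5/C6/C7/C8/C9/C10. C15–C4–C5 is a methyl alkyne, C3 is carbon monoxide, and C2–C1 with C10(C14) is the outer double bond of a 1,1-disubstituted allene.
- **Key disconnection:** a rhodium-catalysed allenic Pauson–Khand cyclocarbonylation of the acyclic allene-yne 21 forms C1–C5, C2–C3 and C3–C4. Neither carbocycle exists before it; the seven-membered ring closes in the oxidative coupling and the five-membered ring on carbonylative reductive elimination (22).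
- **After the key step:** hydrogen-atom-transfer hydration of C1=C10 on the α-face (C1–OH, C10–H), PMB removal, angelate on O8, TBS removal.
- **Before the key step:** C8 comes from (S)-butane-1,2,4-triol. C9–C10 is made by acetylide alkylation and C14 by copper-catalysed SN2′ methylation to the allene. C6 and C7 are set by an Evans syn aldol of the C11 imide with but-2-ynal, and the C11 carbinol acetate is made from the ester.

Key step: step 13

Remark: guaiane numbering is used throughout and β is the face of the C10 methyl group; the dibutylboron enolate of step 8 is assumed to keep its β-PMB-oxy group at −78 °C.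

## Route

Step 1
Reactants: 1 (S)-butane-1,2,4-triol
Product: 2 [(2S,4S)-2-(4-methoxyphenyl)-1,3-dioxan-4-yl]methanol
Conditions: 4-MeOC6H4CH(OMe)2, CSA (cat.), CH2Cl2, rt
Reagents that add atoms: 4-methoxybenzaldehyde dimethyl acetal, COC(OC)c1ccc(OC)cc1
Why: Acid-catalysed transacetalisation under equilibrium control should tie O8 and O11 into the six-membered p-methoxybenzylidene acetal (aryl and CH2OH both equatorial, which sets the acetal carbon) and leave the primary C9 hydroxyl free, with C8 taken unchanged from the triol.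

Step 2
Reactants: 2 [(2S,4S)-2-(4-methoxyphenyl)-1,3-dioxan-4-yl]methanol
Product: 3 [(2S,4S)-2-(4-methoxyphenyl)-1,3-dioxan-4-yl]methyl trifluoromethanesulfonate
Conditions: Tf2O, 2,6-lutidine, CH2Cl2, −78 °C; used crude
Reagents that add atoms: trifluoromethanesulfonic anhydride, O=S(=O)(OS(=O)(=O)C(F)(F)F)C(F)(F)F
Why: O-Sulfonylation of the primary alcohol under buffered conditions gives a triflate reactive enough for alkylation next to the acetal oxygen, and no stereocentre is touched.

Step 3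
Reactants: 3 [(2S,4S)-2-(4-methoxyphenyl)-1,3-dioxan-4-yl]methyl trifluoromethanesulfonate; 4 3-methoxyprop-1-yne (methyl ether of prop-2-yn-1-ol)
Product: 5 (2S,4R)-4-(4-methoxybut-2-yn-1-yl)-2-(4-methoxyphenyl)-1,3-dioxane
Conditions: 4, n-BuLi, THF, −78 °C; then 3, DMPU, −78 → −20 °C
Reagents that add atoms: none
Why: SN2 alkylation of the lithium acetylide by the primary triflate forms C9–C10, the triflate making up for the retarding β-oxygen.

Step 4
Reactants: 5 (2S,4R)-4-(4-methoxybut-2-yn-1-yl)-2-(4-methoxyphenyl)-1,3-dioxane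
Product: 6 (2S,4R)-2-(4-methoxyphenyl)-4-(2-methylbuta-2,3-dien-1-yl)-1,3-dioxane
Conditions: MeMgBr, CuBr (10 mol %), Et2O, 0 °C → rt
Reagents that add atoms: methylmagnesium bromide, C[Mg]Br
Why: Copper-catalysed SN2′ substitution of the propargylic methyl ether by the Grignard reagent should place the methyl group (C14) on C10 and expel methoxide from C2, giving the terminal 1,1-disubstituted allene.

Step 5
Reactants: 6 (2S,4R)-2-(4-methoxyphenyl)-4-(2-methylbuta-2,3-dien-1-yl)-1,3-dioxane
Product: 7 (3R)-3-[(4-methoxybenzyl)oxy]-5-methylhepta-5,6-dien-1-ol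
Conditions: iBu2AlH, CH2Cl2, −78 → 0 °C; Rochelle salt work-up
Reagents that add atoms: none
Why: Regioselective reductive opening of the p-methoxybenzylidene acetal: aluminium binds the less hindered oxygen (O11) and hydride cleaves that C–O bond, so the PMB ether stays on the secondary O8 and the primary C11 alcohol is freed.

Step 6
Reactants: 7 (3R)-3-[(4-methoxybenzyl)oxy]-5-methylhepta-5,6-dien-1-ol
Product: 9 (3R)-3-[(4-methoxybenzyl)oxy]-5-methylhepta-5,6-dienoic acid, via aldehyde 8 (not isolated)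
Conditions: TEMPO (20 mol %), PhI(OAc)2, MeCN/H2O, rt
Reagents that add atoms: water, O
Why: Oxoammonium (TEMPO) oxidation takes the primary alcohol to the aldehyde and, through its hydrate, to the acid under near-neutral conditions that spare the PMB ether and the allene.

Step 7
Reactants: 9 (3R)-3-[(4-methoxybenzyl)oxy]-5-methylhepta-5,6-dienoic acid; 10 (R)-4-benzyloxazolidin-2-one
Product: 12 (4R)-4-benzyl-3-{(3R)-3-[(4-methoxybenzyl)oxy]-5-methylhepta-5,6-dienoyl}oxazolidin-2-one, via mixed pivalic anhydride 11 (not isolated)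
Conditions: PivCl, Et3N, THF, −20 °C; then 10, LiCl, rt
Reagents that add atoms: none
Why: N-Acylation of the oxazolidinone through the mixed pivalic anhydride with LiCl/Et3N activation avoids strong base, so the β-alkoxy acid is not exposed to elimination.

Step 8
Reactants: 12 (4R)-4-benzyl-3-{(3R)-3-[(4-methoxybenzyl)oxy]-5-methylhepta-5,6-dienoyl}oxazolidin-2-one; 13 but-2-ynal
Product: 16 (4R)-4-benzyl-3-[(2S,3R)-3-hydroxy-2-{(1R)-1-[(4-methoxybenzyl)oxy]-3-methylpenta-3,4-dien-1-yl}hex-4-ynoyl]oxazolidin-2-one, via boron enolate 14 (not isolated), via boron aldolate 15 (not isolated)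
Conditions: Bu2BOTf, iPr2NEt, CH2Cl2, −78 → 0 °C; then 13, −78 → −20 °C; pH 7 buffer, MeOH, H2O2, 0 °C
Reagents that add atoms: none
Why: Evans syn aldol: soft enolisation gives the covalent Z-boron enolate, which adds to the ynal through a Zimmerman–Traxler chair on the face away from the benzyl group of the (R)-auxiliary, setting C7 (S) and C6 (R) syn to each other while C8 is a spectator.

Step 9
Reactants: 16 (4R)-4-benzyl-3-[(2S,3R)-3-hydroxy-2-{(1R)-1-[(4-methoxybenzyl)oxy]-3-methylpenta-3,4-dien-1-yl}hex-4-ynoyl]oxazolidin-2-one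
Product: 17 methyl (2S,3R)-3-hydroxy-2-{(1R)-1-[(4-methoxybenzyl)oxy]-3-methylpenta-3,4-dien-1-yl}hex-4-ynoate
Conditions: MeMgBr, MeOH, CH2Cl2, 0 °C
Reagents that add atoms: methanol, CO
Why: Magnesium methoxide transesterification, helped by chelation of the free β-hydroxyl to the exocyclic carbonyl, releases the auxiliary without retro-aldol cleavage or epimerisation at C7.

Step 10
Reactants: 17 methyl (2S,3R)-3-hydroxy-2-{(1R)-1-[(4-methoxybenzyl)oxy]-3-methylpenta-3,4-dien-1-yl}hex-4-ynoate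
Product: 18 methyl (2R,3R)-3-[(tert-butyldimethylsilyl)oxy]-2-{(1R)-1-[(4-methoxybenzyl)oxy]-3-methylpenta-3,4-dien-1-yl}hex-4-ynoate
Conditions: TBSOTf, 2,6-lutidine, CH2Cl2, −78 → 0 °C
Reagents that add atoms: tert-butyldimethylsilyl trifluoromethanesulfonate, CC(C)(C)[Si](C)(C)OS(=O)(=O)C(F)(F)F
Why: Silylation of the hindered propargylic alcohol with the silyl triflate protects O6 for the rest of the route (the descriptor at C7 changes only because the priorities change).

Step 11
Reactants: 18 methyl (2R,3R)-3-[(tert-butyldimethylsilyl)oxy]-2-{(1R)-1-[(4-methoxybenzyl)oxy]-3-methylpenta-3,4-dien-1-yl}hex-4-ynoate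
Product: 20 (3R,4R)-4-[(tert-butyldimethylsilyl)oxy]-3-{(1R)-1-[(4-methoxybenzyl)oxy]-3-methylpenta-3,4-dien-1-yl}-2-methylhept-5-yn-2-ol, via methyl ketone 19 (not isolated)
Conditions: MeMgCl, CeCl3, THF, −78 → 0 °C
Reagents that add atoms: methylmagnesium chloride, C[Mg]Cl
Why: Double addition of the cerium-modified Grignard reagent to the ester builds the C11 carbinol with C12 and C13, the weakly basic organocerium adding to the intermediate ketone faster than it enolises it, so C7 is not epimerised and neither β-oxygen is eliminated.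

Step 12
Reactants: 20 (3R,4R)-4-[(tert-butyldimethylsilyl)oxy]-3-{(1R)-1-[(4-methoxybenzyl)oxy]-3-methylpenta-3,4-dien-1-yl}-2-methylhept-5-yn-2-ol
Product: 21 (3R,4R)-4-[(tert-butyldimethylsilyl)oxy]-3-{(1R)-1-[(4-methoxybenzyl)oxy]-3-methylpenta-3,4-dien-1-yl}-2-methylhept-5-yn-2-yl acetate (the allene-yne)
Conditions: LiN(SiMe3)2, THF, −78 °C; then Ac2O, −78 → 0 °C
Reagents that add atoms: acetic anhydride, CC(=O)OC(C)=O
Why: O-Acylation of the lithium alkoxide is the reliable way to acetylate a hindered tertiary alcohol, and at −78 °C silyl transfer from the secondary O6 to the tertiary oxygen is not expected.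

Step 13
Reactants: 21 (3R,4R)-4-[(tert-butyldimethylsilyl)oxy]-3-{(1R)-1-[(4-methoxybenzyl)oxy]-3-methylpenta-3,4-dien-1-yl}-2-methylhept-5-yn-2-yl acetate
Product: 22 (6R,7R,8R)-11-acetoxy-6-[(tert-butyldimethylsilyl)oxy]-8-[(4-methoxybenzyl)oxy]guaia-1(10),4-dien-3-one
Conditions: [Rh(CO)2Cl]2 (10 mol %), CO (1 atm), toluene (0.01 M), 90 °C
Reagents that add atoms: carbon monoxide, [C-]#[O+]
Why: Monovalent rhodium binds the C4≡C5 alkyne and the distal C1=C2 bond of the allene and couples them oxidatively, which forms C1–C5 and a rhodacyclopentene (Rh on C2 and C4) that already contains the seven-membered carbocycle; CO then inserts and reductive elimination forms C2–C3 and C3–C4. The closest known reaction type is the [Rh(CO)2Cl]2-catalysed allenic Pauson–Khand reaction of allene-ynes with a four-atom tether, which gives 4-alkylidenecyclopentenones fused to seven-membered rings. The seven-membered ring closes in the oxidative coupling by joining alkyne carbon C5 to the central allene carbon C1 across the tether C6–C9 plus C10, and the cyclopentenone closes by the carbonylative [2+2+1] union of C2, C3 (from CO) and C4. No stereocentre is created, and C6, C7 and C8 lie in the tether and are not touched. The step needs the distal and not the proximal allene bond, and carbonylation in place of cycloisomerisation: rhodium and the 1,1-disubstitution at C10 direct the metal to the unhindered C1=C2 bond, and the unsubstituted C2 terminus offers no β-hydrogen for the competing ene-type pathway. The three branching substituents on C6, C7 and C8 should bias the tether toward the folded conformer that the medium ring needs.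

Step 14
Reactants: 22 (6R,7R,8R)-11-acetoxy-6-[(tert-butyldimethylsilyl)oxy]-8-[(4-methoxybenzyl)oxy]guaia-1(10),4-dien-3-one
Product: 24 (1R,6R,7R,8R,10S)-11-acetoxy-6-[(tert-butyldimethylsilyl)oxy]-1-hydroxy-8-[(4-methoxybenzyl)oxy]guai-4-en-3-one, via hydroperoxide 23 (not isolated)
Conditions: Mn(dpm)3 (10 mol %, dpm = 2,2,6,6-tetramethylheptane-3,5-dionate), PhSiH3, O2 (1 atm), iPrOH/CH2Cl2, 0 °C; then P(OEt)3
Reagents that add atoms: dioxygen, O=O
Why: Mukaiyama hydration by hydrogen atom transfer: the manganese hydride should deliver H to C10, the δ-terminus of the dienone, from the α-face opposite the three β-substituents on C6, C7 and C8 (setting C10), and the delocalised radical should take up O2 at C1 anti to the new β-methyl and the C6 silyloxy group (setting C1 and keeping the C4=C5 enone), after which the phosphite reduces the hydroperoxide.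

Step 15
Reactants: 24 (1R,6R,7R,8R,10S)-11-acetoxy-6-[(tert-butyldimethylsilyl)oxy]-1-hydroxy-8-[(4-methoxybenzyl)oxy]guai-4-en-3-one
Product: 25 (1R,6R,7R,8R,10S)-11-acetoxy-6-[(tert-butyldimethylsilyl)oxy]-1,8-dihydroxyguai-4-en-3-one
Conditions: DDQ, CH2Cl2/pH 7 buffer, 0 °C
Reagents that add atoms: none
Why: Oxidative cleavage of the PMB ether by DDQ (single-electron oxidation, then hydrolysis of the oxocarbenium ion) frees O8 and leaves the silyl ether, the acetate, the enone and the tertiary alcohol alone.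

Step 16
Reactants: 25 (1R,6R,7R,8R,10S)-11-acetoxy-6-[(tert-butyldimethylsilyl)oxy]-1,8-dihydroxyguai-4-en-3-one; 26 angelic acid
Product: 28 (1R,6R,7R,8R,10S)-11-acetoxy-8-(angeloyloxy)-6-[(tert-butyldimethylsilyl)oxy]-1-hydroxyguai-4-en-3-one, via mixed anhydride 27 (not isolated)
Conditions: 26, 2,4,6-Cl3C6H2COCl, Et3N, toluene, rt; then 25, 75 °C
Reagents that add atoms: none
Why: Yamaguchi esterification with the preformed mixed anhydride and no nucleophilic catalyst should acylate the secondary C8 hydroxyl without Z-to-E isomerisation of the angelate and before acetyl transfer from O11 can compete, the tertiary C1 hydroxyl being inert.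

Step 17
Reactants: 28 (1R,6R,7R,8R,10S)-11-acetoxy-8-(angeloyloxy)-6-[(tert-butyldimethylsilyl)oxy]-1-hydroxyguai-4-en-3-one
Product: 29 (1R,6R,7S,8R,10S)-11-acetoxy-8-(angeloyloxy)-1,6-dihydroxyguai-4-en-3-one (target, CNP0273287.1)
Conditions: HF·pyridine, pyridine/THF, 0 °C → rt
Reagents that add atoms: none
Why: Fluoride-mediated desilylation under buffered, mildly acidic conditions frees O6 without the base-induced acyl migration that the neighbouring acetate and angelate would allow.

## Compound list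

1 | (S)-butane-1,2,4-triol | OCC[C@H](O)CO | starting material
2 | [(2S,4S)-2-(4-methoxyphenyl)-1,3-dioxan-4-yl]methanol | OC[C@@H]1CCO[C@H](c2ccc(OC)cc2)O1 | intermediate
3 | [(2S,4S)-2-(4-methoxyphenyl)-1,3-dioxan-4-yl]methyl trifluoromethanesulfonate | O=S(=O)(OC[C@@H]1CCO[C@H](c2ccc(OC)cc2)O1)C(F)(F)F | intermediate
4 | 3-methoxyprop-1-yne | C#CCOC | starting material
5 | (2S,4R)-4-(4-methoxybut-2-yn-1-yl)-2-(4-methoxyphenyl)-1,3-dioxane | COCC#CC[C@@H]1CCO[C@H](c2ccc(OC)cc2)O1 | intermediate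
6 | (2S,4R)-2-(4-methoxyphenyl)-4-(2-methylbuta-2,3-dien-1-yl)-1,3-dioxane | C=C=C(C)C[C@@H]1CCO[C@H](c2ccc(OC)cc2)O1 | intermediate
7 | (3R)-3-[(4-methoxybenzyl)oxy]-5-methylhepta-5,6-dien-1-ol | OCC[C@H](OCc1ccc(OC)cc1)CC(C)=C=C | intermediate
8 | (3R)-3-[(4-methoxybenzyl)oxy]-5-methylhepta-5,6-dienal (not isolated) | O=CC[C@H](OCc1ccc(OC)cc1)CC(C)=C=C | intermediate
9 | (3R)-3-[(4-methoxybenzyl)oxy]-5-methylhepta-5,6-dienoic acid | OC(=O)C[C@H](OCc1ccc(OC)cc1)CC(C)=C=C | intermediate
10 | (R)-4-benzyloxazolidin-2-one | O=C1N[C@H](Cc2ccccc2)CO1 | starting material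
11 | mixed pivalic anhydride of 9 (not isolated) | CC(C)(C)C(=O)OC(=O)C[C@H](OCc1ccc(OC)cc1)CC(C)=C=C | intermediate
12 | (4R)-4-benzyl-3-{(3R)-3-[(4-methoxybenzyl)oxy]-5-methylhepta-5,6-dienoyl}oxazolidin-2-one | O=C(C[C@H](OCc1ccc(OC)cc1)CC(C)=C=C)N1[C@H](Cc2ccccc2)COC1=O | intermediate
13 | but-2-ynal | CC#CC=O | starting material
14 | Z-dibutylboron enolate of 12 (not isolated) | CCCCB(CCCC)O/C(=C\[C@H](OCc1ccc(OC)cc1)CC(C)=C=C)N1[C@H](Cc2ccccc2)COC1=O | intermediate
15 | dibutylboron aldolate of 16 (not isolated) | CC#C[C@H](OB(CCCC)CCCC)[C@H](C(=O)N1[C@H](Cc2ccccc2)COC1=O)[C@H](OCc1ccc(OC)cc1)CC(C)=C=C | intermediate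
16 | (4R)-4-benzyl-3-[(2S,3R)-3-hydroxy-2-{(1R)-1-[(4-methoxybenzyl)oxy]-3-methylpenta-3,4-dien-1-yl}hex-4-ynoyl]oxazolidin-2-one | CC#C[C@H](O)[C@H](C(=O)N1[C@H](Cc2ccccc2)COC1=O)[C@H](OCc1ccc(OC)cc1)CC(C)=C=C | intermediate
17 | methyl (2S,3R)-3-hydroxy-2-{(1R)-1-[(4-methoxybenzyl)oxy]-3-methylpenta-3,4-dien-1-yl}hex-4-ynoate | CC#C[C@H](O)[C@H](C(=O)OC)[C@H](OCc1ccc(OC)cc1)CC(C)=C=C | intermediate
18 | methyl (2R,3R)-3-[(tert-butyldimethylsilyl)oxy]-2-{(1R)-1-[(4-methoxybenzyl)oxy]-3-methylpenta-3,4-dien-1-yl}hex-4-ynoate | CC#C[C@H](O[Si](C)(C)C(C)(C)C)[C@H](C(=O)OC)[C@H](OCc1ccc(OC)cc1)CC(C)=C=C | intermediate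
19 | (3R,4R)-4-[(tert-butyldimethylsilyl)oxy]-3-{(1R)-1-[(4-methoxybenzyl)oxy]-3-methylpenta-3,4-dien-1-yl}hept-5-yn-2-one (not isolated) | CC#C[C@H](O[Si](C)(C)C(C)(C)C)[C@H](C(C)=O)[C@H](OCc1ccc(OC)cc1)CC(C)=C=C | intermediate
20 | (3R,4R)-4-[(tert-butyldimethylsilyl)oxy]-3-{(1R)-1-[(4-methoxybenzyl)oxy]-3-methylpenta-3,4-dien-1-yl}-2-methylhept-5-yn-2-ol | CC#C[C@H](O[Si](C)(C)C(C)(C)C)[C@H](C(C)(C)O)[C@H](OCc1ccc(OC)cc1)CC(C)=C=C | intermediate
21 | (3R,4R)-4-[(tert-butyldimethylsilyl)oxy]-3-{(1R)-1-[(4-methoxybenzyl)oxy]-3-methylpenta-3,4-dien-1-yl}-2-methylhept-5-yn-2-yl acetate | CC#C[C@H](O[Si](C)(C)C(C)(C)C)[C@H](C(C)(C)OC(C)=O)[C@H](OCc1ccc(OC)cc1)CC(C)=C=C | intermediate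
22 | (6R,7R,8R)-11-acetoxy-6-[(tert-butyldimethylsilyl)oxy]-8-[(4-methoxybenzyl)oxy]guaia-1(10),4-dien-3-one | COc1ccc(CO[C@@H]2CC(C)=C3CC(=O)C(C)=C3[C@H](O[Si](C)(C)C(C)(C)C)[C@@H]2C(C)(C)OC(C)=O)cc1 | intermediate
23 | 1α-hydroperoxide of 24 (not isolated) | COc1ccc(CO[C@@H]2C[C@H](C)[C@]3(OO)CC(=O)C(C)=C3[C@H](O[Si](C)(C)C(C)(C)C)[C@@H]2C(C)(C)OC(C)=O)cc1 | intermediate
24 | (1R,6R,7R,8R,10S)-11-acetoxy-6-[(tert-butyldimethylsilyl)oxy]-1-hydroxy-8-[(4-methoxybenzyl)oxy]guai-4-en-3-one | COc1ccc(CO[C@@H]2C[C@H](C)[C@]3(O)CC(=O)C(C)=C3[C@H](O[Si](C)(C)C(C)(C)C)[C@@H]2C(C)(C)OC(C)=O)cc1 | intermediate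
25 | (1R,6R,7R,8R,10S)-11-acetoxy-6-[(tert-butyldimethylsilyl)oxy]-1,8-dihydroxyguai-4-en-3-one | O[C@@H]1C[C@H](C)[C@]2(O)CC(=O)C(C)=C2[C@H](O[Si](C)(C)C(C)(C)C)[C@@H]1C(C)(C)OC(C)=O | intermediate
26 | angelic acid, (Z)-2-methylbut-2-enoic acid | C/C=C(/C)C(=O)O | starting material
27 | angelic 2,4,6-trichlorobenzoic mixed anhydride (not isolated) | C/C=C(/C)C(=O)OC(=O)c1c(Cl)cc(Cl)cc1Cl | intermediate
28 | (1R,6R,7R,8R,10S)-11-acetoxy-8-(angeloyloxy)-6-[(tert-butyldimethylsilyl)oxy]-1-hydroxyguai-4-en-3-one | C/C=C(/C)C(=O)O[C@@H]1C[C@H](C)[C@]2(O)CC(=O)C(C)=C2[C@H](O[Si](C)(C)C(C)(C)C)[C@@H]1C(C)(C)OC(C)=O | intermediate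
29 | (1R,6R,7S,8R,10S)-11-acetoxy-8-(angeloyloxy)-1,6-dihydroxyguai-4-en-3-one (CNP0273287.1) | C/C=C(/C)C(=O)O[C@@H]1C[C@H](C)[C@]2(O)CC(=O)C(C)=C2[C@H](O)[C@@H]1C(C)(C)OC(C)=O | target

## Step count and risks

Total steps: 17. Longest linear sequence: 17 steps, from 1 to 29.

**Step 13 (cyclocarbonylation).** The closure of the seven-membered ring may be slower than catalyst decay and intermolecular coupling, because the propargylic silyl ether and the tertiary acetate crowd the alkyne and the open chain lets the two arms rotate apart.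
The fallback reshapes the precursor with a ring template; it sets out from 17 and comes back at 22.
- Addition of MeMgCl/CeCl3 to the hydroxy ester 17 would give the C6,C11-diol F1.
- 2-Methoxypropene with PPTS would close the six-membered C6,C11-acetonide F2. This 1,3-dioxane holds the alkyne arm and the allene arm cis on adjacent ring carbons and removes both bulky acyclic groups.
- The same [Rh(CO)2Cl]2/CO cyclocarbonylation would then give the acetonide dienone F3.
- Aqueous acetic acid would release the diol dienone F4.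
- TBSOTf/2,6-lutidine at −78 °C would silylate the secondary C6 hydroxyl to the silyl ether F5.
- Ac2O/DMAP/Et3N would acetylate the tertiary hydroxyl and return to 22.

**Step 14 (hydration).** The hydrogen atom may reach C10 from the β-face, or oxygen may be captured at C4 in place of C1.
The fallback replaces the radical hydration by an ionic sequence with a directed hydrogenation; it sets out from 22 and comes back at 24.
- mCPBA (NaHCO3, CH2Cl2, 0 °C) should epoxidise the electron-richer C1=C10 bond from the open α-face to the 1α,10α-epoxide F6.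
- TMSOTf/2,6-lutidine, then DBU and a dilute acid work-up, should open the C10–O bond (the C1 cation is disfavoured next to the enone) with loss of a C14 proton, giving the 1α-hydroxy-10(14)-ene F7.
- Hydrogenation with [Ir(cod)(PCy3)(py)]PF6 and H2 in CH2Cl2, directed by the C1 hydroxyl, should add hydrogen to C10 from the α-face and give 24.

**Step 8 (aldol).** The enolate may lose the C8 PMB-oxy group by β-elimination, and the neighbouring C8 centre may erode the facial control of the auxiliary.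
The fallback uses substrate control without an auxiliary and without an enolate that carries a β-leaving group. It sets out from 9 and comes back at 20; here the carboxyl carbon of 9 becomes C6, C11 comes from acetone, and C4, C5 and C15 come from propyne.
- TMSCHN2 would give the methyl ester F8, and DDQ the β-hydroxy ester F9.
- The Fráter–Seebach dianion (LiN(iPr)2, 2.2 equiv, THF, −78 → −20 °C) would add to acetone anti to the C8 alkoxide and give the diol ester F10, with C7 set.
- 4-Methoxybenzyl trichloroacetimidate with La(OTf)3 (cat.) would etherify the secondary hydroxyl to the PMB ether F11.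
- MeNHOMe·HCl/iPrMgCl would give the Weinreb amide F12, and CH3C≡CMgBr the ynone F13.
- Corey–Bakshi–Shibata reduction with the oxazaborolidine enantiomer that delivers the (6R)-carbinol (the (R)-catalyst if the propynyl group acts as the small substituent) would give the C6,C11-diol F1, the compound that also opens the first fallback.
- TBSOTf/2,6-lutidine at −78 °C would silylate its secondary hydroxyl and return to 20.

## Further compounds

F1 | step 13 | C6,C11-diol of the allene-yne chain (20 without the silyl group) | CC#C[C@H](O)[C@H](C(C)(C)O)[C@H](OCc1ccc(OC)cc1)CC(C)=C=C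
F2 | step 13 | C6,C11-acetonide of F1 (2,2,4,4-tetramethyl-1,3-dioxane with the propynyl group on C6 and the allene arm on C7, cis) | CC#C[C@@H]1OC(C)(C)OC(C)(C)[C@@H]1[C@H](OCc1ccc(OC)cc1)CC(C)=C=C
F3 | step 13 | 6,11-O-isopropylidene-8-[(4-methoxybenzyl)oxy]guaia-1(10),4-dien-3-one | COc1ccc(CO[C@@H]2CC(C)=C3CC(=O)C(C)=C3[C@@H]4OC(C)(C)OC(C)(C)[C@H]24)cc1
F4 | step 13 | 6,11-dihydroxy-8-[(4-methoxybenzyl)oxy]guaia-1(10),4-dien-3-one | COc1ccc(CO[C@@H]2CC(C)=C3CC(=O)C(C)=C3[C@H](O)[C@@H]2C(C)(C)O)cc1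
F5 | step 13 | 6-[(tert-butyldimethylsilyl)oxy]-11-hydroxy-8-[(4-methoxybenzyl)oxy]guaia-1(10),4-dien-3-one | COc1ccc(CO[C@@H]2CC(C)=C3CC(=O)C(C)=C3[C@H](O[Si](C)(C)C(C)(C)C)[C@@H]2C(C)(C)O)cc1
F6 | step 14 | 1α,10α-epoxide of 22 | COc1ccc(CO[C@@H]2C[C@@]4(C)O[C@]43CC(=O)C(C)=C3[C@H](O[Si](C)(C)C(C)(C)C)[C@@H]2C(C)(C)OC(C)=O)cc1
F7 | step 14 | 11-acetoxy-6-[(tert-butyldimethylsilyl)oxy]-1α-hydroxy-8-[(4-methoxybenzyl)oxy]guaia-4,10(14)-dien-3-one | COc1ccc(CO[C@@H]2CC(=C)[C@]3(O)CC(=O)C(C)=C3[C@H](O[Si](C)(C)C(C)(C)C)[C@@H]2C(C)(C)OC(C)=O)cc1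
F8 | step 8 | methyl (3R)-3-[(4-methoxybenzyl)oxy]-5-methylhepta-5,6-dienoate | COC(=O)C[C@H](OCc1ccc(OC)cc1)CC(C)=C=C
F9 | step 8 | methyl (3R)-3-hydroxy-5-methylhepta-5,6-dienoate | COC(=O)C[C@H](O)CC(C)=C=C
F10 | step 8 | methyl (2S,3R)-3-hydroxy-2-(2-hydroxypropan-2-yl)-5-methylhepta-5,6-dienoate | COC(=O)[C@H](C(C)(C)O)[C@H](O)CC(C)=C=C
F11 | step 8 | 3-O-(4-methoxybenzyl) ether of F10 | COC(=O)[C@H](C(C)(C)O)[C@H](OCc1ccc(OC)cc1)CC(C)=C=C
F12 | step 8 | N-methoxy-N-methyl amide of F11 | CON(C)C(=O)[C@H](C(C)(C)O)[C@H](OCc1ccc(OC)cc1)CC(C)=C=C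
F13 | step 8 | prop-1-ynyl ketone from F12 (C6 ketone, C11 carbinol, C8 PMB ether) | CC#CC(=O)[C@H](C(C)(C)O)[C@H](OCc1ccc(OC)cc1)CC(C)=C=C
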